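Everything rests on opening the carbocycle of the 7-oxabicyclo[2.2.1]heptane at C3–C4 and C5–C6. Without O7 and the C2 bromine, ring C1–C6 is a cyclohexene with the methyl group on C1 and a fully substituted C4 that bears the bromodimethylcyclohexyl group: exactly what isoprene and a 2-substituted acrolein give when they combine in the 1,4 ("para") sense. One catalytic asymmetric Diels–Alder reaction therefore builds this ring, two C–C bonds and the C4 stereocentre, the formyl group acting as placeholder for O7. The dienophile is enantiopure 2-[(1S,4S)-4-bromo-3,3-dimethylcyclohexyl]prop-2-enal, made from sulcatone by bromonium cyclisation and one-carbon homologations; a stereoretentive Baeyer–Villiger oxidation and an anti bromoetherification finish the synthesis.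

Key step: step 6

Structure check: the target is (1R,2R,4S)-2-bromo-4-[(1S,4S)-4-bromo-3,3-dimethylcyclohexyl]-1-methyl-7-oxabicyclo[2.2.1]heptane. The C2 bromine is endo (anti to O7) and the two cyclohexane substituents are trans (both equatorial). The descriptors of dienophile 9 (1S,4S) and cycloadduct 11 (1S; 1′S,4′S) agree with this target when the Baeyer–Villiger step retains configuration, so no structure needed correction.

Design remarks:
- The cyclisation is ended by an enol acetate. An allylsilane or silyl enol ether would be attacked by electrophilic bromine before the prenyl alkene; the enol acetate also gives the ketone directly.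
- C1′ is not set by reducing an exocyclic alkene. The gem-dimethyl group puts an axial methyl on either ring face, so hydrogen delivery cannot be expected to be selective. An epimerisable formyl group at C1′ is used instead, with separation and recycling.
- C1′ is bonded directly to the dienophile carbon. Its influence on the cycloaddition should be small only because its two ring arms are alike up to C2′/C6′.

Assumption: the sense of induction of both chiral catalysts (steps 2 and 6) is taken from their accepted stereochemical models; if the opposite sense were found on these substrates, the antipodal catalyst would be used without other change.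

Step 1
Reactants: 1 6-methylhept-5-en-2-one (sulcatone)
Product: 2 6-methylhepta-1,5-dien-2-yl acetate
Conditions: LDA, THF, −78 °C (ketone added to base); then Ac2O, −78 → 0 °C
Reagents that add atoms: acetic anhydride, CC(=O)OC(C)=O
Why: Kinetic deprotonation of the methyl ketone by the hindered amide base at −78 °C gives the terminal lithium enolate, which acetic anhydride acylates on oxygen (enol ester formation) while the trisubstituted alkene is untouched; no stereocentre is formed, and the enol acetate is chosen as cyclisation terminus because it is nucleophilic enough to trap a tertiary carbocation yet far less reactive towards electrophilic bromine than an allylsilane or a silyl enol ether, which would be brominated before the prenyl alkene.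

Step 2
Reactants: 2 6-methylhepta-1,5-dien-2-yl acetate
Product: 3 (4S)-4-bromo-3,3-dimethylcyclohexan-1-one
Conditions: 1,3-dibromo-5,5-dimethylhydantoin (1.1 equiv), BINOL-derived chiral thiophosphoramide (10 mol %, antipode chosen for 4S), toluene/CH2Cl2, −90 °C; aq. NaHCO3/Na2S2O3
Reagents that add atoms: 1,3-dibromo-5,5-dimethylhydantoin, CC1(C)N(Br)C(=O)N(Br)C1=O
Why: Lewis-base-catalysed enantioselective bromonium-induced cation–olefin cyclisation of the kind established for prenyl-terminated polyenes: the chiral thiophosphoramide–bromine(I) complex delivers bromine to the more electron-rich trisubstituted alkene, the CH2 terminus of the enol acetate opens the bromiranium ion at its tertiary carbon anti to bromine through a chair (6-endo closure), and the acetoxycarbenium ion so formed gives up its acetyl group on work-up to leave the ketone, so that the only stereocentre, C4, is set by the catalyst-chosen face of bromine transfer (Si face of C5 of 2 for 4S).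

Step 3
Reactants: 3 (4S)-4-bromo-3,3-dimethylcyclohexan-1-one
Product: 6 (1S,4S)-4-bromo-3,3-dimethylcyclohexane-1-carbaldehyde, via enol ether 4 (not isolated), via cis aldehyde 5 (not isolated)
Conditions: Ph3P(CH2OMe)Cl, KHMDS, THF, 0 °C; 3, −78 → 0 °C; 2 M HCl, THF, rt; DBU (0.2 equiv), CH2Cl2, rt; chromatography (recovered epimer returned to the DBU treatment)
Reagents that add atoms: (methoxymethyl)triphenylphosphonium chloride, COC[P+](c1ccccc1)(c1ccccc1)c1ccccc1.[Cl-]; water, O
Why: Wittig methoxymethylenation of the ketone (the neopentyl-type bromide is inert to the ylide) and acid hydrolysis of the enol ether give the one-carbon homologous aldehyde as both C1 epimers, because the gem-dimethyl group puts an axial methyl group on whichever ring face is attacked and so leaves protonation at C1 without a dependable bias; the enolisable formyl centre is therefore equilibrated with DBU towards the diequatorial trans isomer, which is expected to be favoured only modestly since an axial bromine next to the quaternary carbon costs little, and this isomer is separated while the remainder is returned to the equilibration, the C4 bromide being untouched throughout.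

Step 4
Reactants: 6 (1S,4S)-4-bromo-3,3-dimethylcyclohexane-1-carbaldehyde
Product: 8 2-[(1S,4S)-4-bromo-3,3-dimethylcyclohexyl]acetaldehyde, via enol ether 7 (not isolated)
Conditions: Ph3P(CH2OMe)Cl, KHMDS, THF, 0 °C; 6, −78 → 0 °C; then 2 M HCl, THF, rt
Reagents that add atoms: (methoxymethyl)triphenylphosphonium chloride, COC[P+](c1ccccc1)(c1ccccc1)c1ccccc1.[Cl-]; water, O
Why: A second Wittig methoxymethylenation and enol ether hydrolysis lengthen the chain by one more carbon; addition of the ylide to the aldehyde at −78 °C is much faster than α-deprotonation, so the C1 configuration of 6 is carried into 8, where that carbon is β to the carbonyl group and can no longer epimerise.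

Step 5
Reactants: 8 2-[(1S,4S)-4-bromo-3,3-dimethylcyclohexyl]acetaldehyde
Product: 9 2-[(1S,4S)-4-bromo-3,3-dimethylcyclohexyl]prop-2-enal
Conditions: 37% aq. CH2O, pyrrolidine (10 mol %), EtCO2H (10 mol %), i-PrOH, 45 °C
Reagents that add atoms: formaldehyde, C=O
Why: Organocatalytic α-methylenation of an aldehyde (enamine Mannich reaction with formaldehyde followed by elimination of the amine) installs the C=CH2 group; no stereocentre is formed, C1′ is not enolisable in 8, and the reaction is stopped at full conversion so that the amine does not isomerise the product into its conjugated cyclohexylidene isomer.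

Step 6
Reactants: 9 2-[(1S,4S)-4-bromo-3,3-dimethylcyclohexyl]prop-2-enal; 10 isoprene (2-methylbuta-1,3-diene)
Product: 11 (1S)-1-[(1S,4S)-4-bromo-3,3-dimethylcyclohexyl]-4-methylcyclohex-3-ene-1-carbaldehyde
Conditions: (S)-B-o-tolyl oxazaborolidine from (S)-α,α-diphenylprolinol, activated with Tf2NH (20 mol %), isoprene (5 equiv), CH2Cl2, −78 → −40 °C
Reagents that add atoms: none
Why: The triflimide-activated oxazaborolidine binds the formyl oxygen syn to the formyl hydrogen (B–O coordination plus a formyl C–H···O contact to the ring oxygen), which holds the s-trans enal over one aryl group of the catalyst and lowers its LUMO; isoprene then adds in a concerted, asynchronous [4+2] cycloaddition in which the bond from the dienophile CH2 to the diene terminus next to C–CH3 (C5–C6 of the target) runs ahead of the bond to the substituted α-carbon (C3–C4). The closest known reaction type is the oxazaborolidinium-catalysed Diels–Alder reaction of 2-alkyl- and 2-bromoacroleins with isoprene and related dienes. The one ring closed, cyclohexene C1–C6, forms by intermolecular suprafacial [4+2] addition, both σ-bonds in one step and without an endo/exo issue because the diene termini are unsubstituted. The only new stereocentre, quaternary C4, is set by the catalyst: the aryl group screens one π-face and the diene is expected to add to the Si face of the α-carbon, which gives 1S. The step needs para regioselectivity, which follows from the large HOMO coefficient at C1 of isoprene meeting the large LUMO coefficient at the β-carbon of the Lewis-acid-bound enal, and face selectivity, which must come from the catalyst because C1′, although bonded directly to the dienophile carbon, carries two ring arms that are alike up to C2′/C6′ and so gives little bias, while C4′ is remote. α-Branching slows the addition, hence the strongly activated catalyst, excess diene and low temperature, under which the secondary bromide is inert.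

Step 7
Reactants: 11 (1S)-1-[(1S,4S)-4-bromo-3,3-dimethylcyclohexyl]-4-methylcyclohex-3-ene-1-carbaldehyde
Product: 13 (1S)-1-[(1S,4S)-4-bromo-3,3-dimethylcyclohexyl]-4-methylcyclohex-3-en-1-ol, via formate 12 (not isolated)
Conditions: Me3SiOOSiMe3 (1.5 equiv), TMSOTf (10 mol %), CH2Cl2, −78 → −30 °C; pyridine; then K2CO3, MeOH, 0 °C
Reagents that add atoms: bis(trimethylsilyl) peroxide, C[Si](C)(C)OO[Si](C)(C)C
Why: Baeyer–Villiger oxidation with bis(trimethylsilyl) peroxide under silyl triflate catalysis, an aprotic peroxide system that oxidises carbonyl groups without epoxidising isolated alkenes: the silylperoxy adduct of the aldehyde rearranges with migration of the tertiary alkyl group in preference to hydrogen and with retention at the migrating carbon, and mild methanolysis of the formate then frees the tertiary alcohol, so that the stereocentre made in step 6 becomes the carbinol carbon unchanged.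

Step 8
Reactants: 13 (1S)-1-[(1S,4S)-4-bromo-3,3-dimethylcyclohexyl]-4-methylcyclohex-3-en-1-ol
Product: 14 (1R,2R,4S)-2-bromo-4-[(1S,4S)-4-bromo-3,3-dimethylcyclohexyl]-1-methyl-7-oxabicyclo[2.2.1]heptane
Conditions: NBS (1.1 equiv), CH2Cl2, 0 °C, dark
Reagents that add atoms: N-bromosuccinimide, O=C1CCC(=O)N1Br
Why: Bromoetherification of a γ,δ-unsaturated tertiary alcohol, as known for terpinen-4-ol-type substrates: N-bromosuccinimide forms bromiranium ions reversibly on both alkene faces, only the one anti to the C–O bond can be opened by the hydroxyl group, which attacks the methyl-bearing tertiary carbon (Markovnikov, 5-exo) and closes the 7-oxabicyclo[2.2.1]heptane, so that C1 (R) and, through anti addition, the endo C2–Br stereocentre (R) follow from the existing C4 configuration.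

Compound list
1 | 6-methylhept-5-en-2-one (sulcatone) | CC(C)=CCCC(C)=O | starting material
2 | 6-methylhepta-1,5-dien-2-yl acetate | C=C(CCC=C(C)C)OC(C)=O | intermediate
3 | (4S)-4-bromo-3,3-dimethylcyclohexan-1-one | CC1(C)CC(=O)CC[C@@H]1Br | intermediate
4 | (4S)-4-bromo-1-(methoxymethylidene)-3,3-dimethylcyclohexane (E/Z mixture, not isolated) | CC1(C)CC(=COC)CC[C@@H]1Br | intermediate
5 | (1R,4S)-4-bromo-3,3-dimethylcyclohexane-1-carbaldehyde (cis epimer, equilibrated and recycled) | CC1(C)C[C@H](C=O)CC[C@@H]1Br | intermediate
6 | (1S,4S)-4-bromo-3,3-dimethylcyclohexane-1-carbaldehyde (trans) | CC1(C)C[C@@H](C=O)CC[C@@H]1Br | intermediate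
7 | (1S,4S)-1-bromo-4-(2-methoxyethenyl)-2,2-dimethylcyclohexane (E/Z mixture, not isolated) | CC1(C)C[C@@H](C=COC)CC[C@@H]1Br | intermediate
8 | 2-[(1S,4S)-4-bromo-3,3-dimethylcyclohexyl]acetaldehyde | CC1(C)C[C@@H](CC=O)CC[C@@H]1Br | intermediate
9 | 2-[(1S,4S)-4-bromo-3,3-dimethylcyclohexyl]prop-2-enal | CC1(C)C[C@@H](C(=C)C=O)CC[C@@H]1Br | intermediate
10 | isoprene (2-methylbuta-1,3-diene) | C=CC(C)=C | starting material
11 | (1S)-1-[(1S,4S)-4-bromo-3,3-dimethylcyclohexyl]-4-methylcyclohex-3-ene-1-carbaldehyde | CC1(C)C[C@@H]([C@]2(C=O)CCC(C)=CC2)CC[C@@H]1Br | intermediate
12 | (1S)-1-[(1S,4S)-4-bromo-3,3-dimethylcyclohexyl]-4-methylcyclohex-3-en-1-yl formate (not isolated) | CC1(C)C[C@@H]([C@]2(OC=O)CCC(C)=CC2)CC[C@@H]1Br | intermediate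
13 | (1S)-1-[(1S,4S)-4-bromo-3,3-dimethylcyclohexyl]-4-methylcyclohex-3-en-1-ol | CC1(C)C[C@@H]([C@]2(O)CCC(C)=CC2)CC[C@@H]1Br | intermediate
14 | (1R,2R,4S)-2-bromo-4-[(1S,4S)-4-bromo-3,3-dimethylcyclohexyl]-1-methyl-7-oxabicyclo[2.2.1]heptane | CC1(C)C[C@@H]([C@@]23CC[C@@](C)(O2)[C@H](Br)C3)CC[C@@H]1Br | target

Total step count: 8. Longest linear sequence: 8 steps (1 → 14); isoprene 10 enters in step 6.

Steps most likely to fail

Step 6 (key step). The α-branched enal may add too slowly, may isomerise under the acidic catalyst to the conjugated cyclohexylidene aldehyde, or may be attacked with too little face selectivity. Fallback: catalyst control is given up in favour of diastereomer separation. Setting out from 9 and 10, the cycloaddition is promoted by an achiral Lewis acid (Me2AlCl, CH2Cl2, −78 °C), which keeps the para orientation. It gives 11 together with its C1 epimer, (1R)-1-[(1S,4S)-4-bromo-3,3-dimethylcyclohexyl]-4-methylcyclohex-3-ene-1-carbaldehyde F1. The pair is taken through the conditions of step 7, in which the epimeric (1R)-1-[(1S,4S)-4-bromo-3,3-dimethylcyclohexyl]-4-methylcyclohex-3-en-1-yl formate F2 is not isolated. The tertiary alcohols 13 and (1R)-1-[(1S,4S)-4-bromo-3,3-dimethylcyclohexyl]-4-methylcyclohex-3-en-1-ol F3 are then separated by preparative chromatography or crystallisation, and the route is rejoined at 13.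

Step 2. The enantiofacial discrimination may be too low with a terminating group that differs from the aryl-terminated polyenes for which such catalysts were developed, or bromination may compete at the enol ester. Fallback: asymmetric catalysis is replaced by resolution. Setting out from 2, the diene is cyclised with stoichiometric bromodiethylsulfonium bromopentachloroantimonate in nitromethane at −25 °C, a reagent made for bromonium-induced cation–olefin cyclisations. This gives ketone 3 as the racemate, that is, together with (4R)-4-bromo-3,3-dimethylcyclohexan-1-one F4. The enantiomers are separated by preparative chromatography on a chiral stationary phase, and the route is rejoined at 3.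

Step 7. Chemoselectivity may be lost: the trisubstituted alkene may be oxidised or ionised by the Lewis-acidic peroxide system, or hydride may migrate in place of the tertiary alkyl group and give the acid. Fallback: the alkene is masked before a conventional peracid oxidation. Setting out from 11, bromine (CH2Cl2, −78 °C) gives (1S)-3,4-dibromo-1-[(1S,4S)-4-bromo-3,3-dimethylcyclohexyl]-4-methylcyclohexane-1-carbaldehyde F5 as the two anti adducts. mCPBA with NaHCO3 in CH2Cl2 then effects the Baeyer–Villiger oxidation to (1S)-3,4-dibromo-1-[(1S,4S)-4-bromo-3,3-dimethylcyclohexyl]-4-methylcyclohexyl formate F6. Zinc dust in AcOH/Et2O at 0 °C removes the vicinal bromines only and returns the alkene, so the route is rejoined at formate 12, which is methanolysed to 13 as in step 7.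

Further compounds
F1 | step 6 | (1R)-1-[(1S,4S)-4-bromo-3,3-dimethylcyclohexyl]-4-methylcyclohex-3-ene-1-carbaldehyde | CC1(C)C[C@@H]([C@@]2(C=O)CCC(C)=CC2)CC[C@@H]1Br
F2 | step 6 | (1R)-1-[(1S,4S)-4-bromo-3,3-dimethylcyclohexyl]-4-methylcyclohex-3-en-1-yl formate | CC1(C)C[C@@H]([C@@]2(OC=O)CCC(C)=CC2)CC[C@@H]1Br
F3 | step 6 | (1R)-1-[(1S,4S)-4-bromo-3,3-dimethylcyclohexyl]-4-methylcyclohex-3-en-1-ol | CC1(C)C[C@@H]([C@@]2(O)CCC(C)=CC2)CC[C@@H]1Br
F4 | step 2 | (4R)-4-bromo-3,3-dimethylcyclohexan-1-one | CC1(C)CC(=O)CC[C@H]1Br
F5 | step 7 | (1S)-3,4-dibromo-1-[(1S,4S)-4-bromo-3,3-dimethylcyclohexyl]-4-methylcyclohexane-1-carbaldehyde (both anti-dibromides) | CC1(C)C[C@@H]([C@]2(C=O)CCC(C)(Br)C(Br)C2)CC[C@@H]1Br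
F6 | step 7 | (1S)-3,4-dibromo-1-[(1S,4S)-4-bromo-3,3-dimethylcyclohexyl]-4-methylcyclohexyl formate (both anti-dibromides) | CC1(C)C[C@@H]([C@]2(OC=O)CCC(C)(Br)C(Br)C2)CC[C@@H]1Br
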